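**Plan**

1. Numbering (germacrane): lactone O–C6, C7, C11(=C13), C12=O is ring C; C8 carries the angelate; C9 is the methylene; C10 is the methyl-bearing ether carbon; C1 the ketone; C2=C3; C4(=C15); C5 the second ether carbon. Ring A is the oxepane O–C5–C6–C7–C8–C9–C10, ring B the oxepinone O–C10–C1–C2–C3–C4–C5.
2. Retrosynthetic cuts, in order: angelate ester; C2=C3 (dehydrogenation next to the C1 ketone); C11=C13 (lactone methylenation); O–C5 (transannular allylic etherification, closing rings A and B together); C4–C5 (Nozaki–Hiyama–Kishi closure of the ten-membered carbocycle); then C8–C9 and O–C10 in one cut (nitrile oxide cycloaddition), giving lactone oxime 9 (fragment 1) and iodo-dienol 15 (fragment 2).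
3. Enabling feature: C8(O)–C9H2–C10(O) is a 1,3-dioxygenated (aldol) array inside ring A, and C10 is flanked by the C1 oxygen. An isoxazoline (C8=N–O–C10, C9 as its CH2) is the masked form: its oxygen becomes the bridging ether oxygen, its N–O bond is a temporary ring bond, and the C1 carbinol (later the ring B ketone) holds magnesium to steer the cycloaddition.
4. Forward order: ring C (Evans aldol, lactonisation) → temporary isoxazoline (fragment union) → N–O cleavage → ten-membered carbocycle → oxygen bridge (rings A and B) → methylene lactone, dienone, angelate.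
5. Stereochemistry: C6 and C7 from the Evans syn-aldol; C1 (temporary) from a CBS reduction; C10 from C1 through the magnesium chelate; C8 from a CBS reduction reinforced by Felkin–Anh control from C7; C5 from the bridge geometry (only the cis-bridged ether can close).

Key step: step 10

Remark on the chemistry: aldehyde 4 is taken as a purchased compound; oxime 9 is used as an E/Z mixture; 25 and 26 are carried as mixtures of C5 epimers (C5 is reset in step 19), so their SMILES leave C5 undefined.

**Route**

Step 1
Reactants: 1 (S)-4-benzyl-1,3-oxazolidin-2-one; 2 methyl 4-chloro-4-oxobutanoate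
Product: 3 methyl 4-[(S)-4-benzyl-2-oxo-1,3-oxazolidin-3-yl]-4-oxobutanoate
Conditions: n-BuLi, THF, −78 °C; then 2, −78 to 0 °C
Reagents that add atoms: none
Why: N-acylation of the lithiated Evans oxazolidinone by the acid chloride (imide formation) is a standard acyl transfer and creates no stereocenter.

Step 2
Reactants: 3 methyl 4-[(S)-4-benzyl-2-oxo-1,3-oxazolidin-3-yl]-4-oxobutanoate; 4 2-[(4-methoxybenzyl)oxy]acetaldehyde
Product: 6 trans-γ-butyrolactone imide (acyl-oxazolidinone on C7; CH2OPMB on C6), via syn-aldol adduct 5 (not isolated)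
Conditions: Bu2BOTf, i-Pr2NEt, CH2Cl2, −78 to 0 °C; 4, −78 °C; pH 7 buffer, MeOH, H2O2; then p-toluenesulfonic acid monohydrate (cat.), CH2Cl2, rt
Reagents that add atoms: none
Why: Evans syn-aldol reaction, in which the Z-dibutylboron enolate of the imide (enolised at the imide α-carbon, not at the ester) adds through a Zimmerman–Traxler chair on the face away from the benzyl group and so sets C6 and C7, after which the γ-hydroxy ester lactonises to the trans-disubstituted lactone.

Step 3
Reactants: 6 trans-γ-butyrolactone imide
Product: 7 S-ethyl thioester of the lactone C7 carboxylic acid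
Conditions: EtSH, n-BuLi, THF, −78 to 0 °C; aq. NH4Cl
Reagents that add atoms: ethanethiol CCS
Why: Thiolate cleavage of the Evans imide (acyl transfer to LiSEt) removes the auxiliary at the more electrophilic exocyclic carbonyl and leaves the lactone and C7 untouched.

Step 4
Reactants: 7 S-ethyl thioester
Product: 8 lactone aldehyde (C8 formyl on C7)
Conditions: Et3SiH, 10% Pd/C, acetone, rt
Reagents that add atoms: none
Why: Fukuyama reduction of the thioester stops at the aldehyde and tolerates the lactone and the PMB ether.

Step 5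
Reactants: 8 lactone aldehyde
Product: 9 lactone aldoxime (fragment 1)
Conditions: NH2OH·HCl, NaOAc, EtOH, 0 °C to rt
Reagents that add atoms: hydroxylamine hydrochloride Cl.NO
Why: Oxime formation (condensation) under acetate buffering avoids β-elimination of the lactone oxygen and epimerisation at C7.

Step 6
Reactants: 10 pent-4-ynoic acid
Product: 11 4-iodopent-4-enoic acid
Conditions: NaI, Me3SiCl, H2O, MeCN, rt
Reagents that add atoms: sodium iodide [Na+].[I-]
Why: Markovnikov hydroiodination of the terminal alkyne by HI generated in the flask gives the 2-iodoalkene needed for the later Nozaki–Hiyama–Kishi closure.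

Step 7
Reactants: 11 4-iodopent-4-enoic acid
Product: 12 4-iodo-N-methoxy-N-methylpent-4-enamide
Conditions: 1,1'-carbonyldiimidazole, CH2Cl2, rt; then MeNHOMe·HCl
Reagents that add atoms: N,O-dimethylhydroxylamine hydrochloride CNOC.Cl
Why: Amide coupling through the acyl imidazolide gives the Weinreb amide without touching the vinyl iodide.

Step 8
Reactants: 12 4-iodo-N-methoxy-N-methylpent-4-enamide; 13 isopropenylmagnesium bromide
Product: 14 6-iodo-2-methylhepta-1,6-dien-3-one
Conditions: THF, −20 to 0 °C; cold 1 M HCl
Reagents that add atoms: none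
Why: Weinreb ketone synthesis, in which the stable magnesium chelate of the tetrahedral adduct prevents over-addition and releases the isopropenyl ketone on acidic work-up.

Step 9
Reactants: 14 6-iodo-2-methylhepta-1,6-dien-3-one
Product: 15 (S)-6-iodo-2-methylhepta-1,6-dien-3-ol (fragment 2)
Conditions: (R)-2-methyl-CBS-oxazaborolidine [(R)-1-methyl-3,3-diphenyltetrahydro-1H,3H-pyrrolo[1,2-c][1,3,2]oxazaborole] (cat.), BH3·SMe2, THF, −20 °C; MeOH
Reagents that add atoms: none
Why: Corey–Bakshi–Shibata reduction, in which the oxazaborolidine binds the ketone with the isopropenyl group as the large substituent and delivers hydride to give the (S)-carbinol at C1.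

Step 10
Reactants: 9 lactone aldoxime; 15 (S)-6-iodo-2-methylhepta-1,6-dien-3-ol
Product: 18 isoxazoline (C8=N–O–C10; C9 as ring CH2; free C1 hydroxyl), via hydroximoyl chloride 16 (not isolated), via nitrile oxide 17 (not isolated)
Conditions: 9, t-BuOCl, CH2Cl2, −78 °C; added slowly to 15, i-PrOH, EtMgBr, CH2Cl2, 0 °C to rt
Reagents that add atoms: none
Why: tert-Butyl hypochlorite chlorinates the oxime to 16, the magnesium alkoxides dehydrochlorinate it to nitrile oxide 17, and 17 adds across C9=C10 of the magnesium alkoxide of 15 in a concerted, asynchronous 1,3-dipolar cycloaddition that forms C8–C9 and O–C10 at once. The closest known reaction type is the magnesium-alkoxide-directed nitrile oxide cycloaddition to allylic alcohols, 1,1-disubstituted ones included. The only ring closed is the isoxazoline, formed by suprafacial [3+2] union of the C–N–O dipole with the alkene between the two fragments; it is a temporary ring whose N–O bond is cut in step 12, and its oxygen becomes the bridging ether oxygen. The new stereocenter C10 is controlled by the C1 carbinol: magnesium bridges the alkoxide oxygen and the nitrile oxide oxygen, the allylic hydrogen sits inside and the chain anti, so the oxygen is delivered syn to the C1 oxygen. The step needs regioselectivity (oxygen to the fully substituted C10), chemoselectivity over the iodoalkene and facial selectivity; the first follows from the polarisation and sterics of the 1,1-disubstituted alkene, the other two from the chelate, which accelerates reaction only at the alkene next to the alkoxide.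

Step 11
Reactants: 18 isoxazoline
Product: 19 C1 triethylsilyl ether of the isoxazoline
Conditions: Et3SiOTf, 2,6-lutidine, CH2Cl2, −78 °C
Reagents that add atoms: triethylsilyl trifluoromethanesulfonate CC[Si](CC)(CC)OS(=O)(=O)C(F)(F)F
Why: Silyl ether formation with the silyl triflate protects the hindered C1 carbinol, whose directing role is over, without touching the isoxazoline.

Step 12
Reactants: 19 C1 triethylsilyl ether of the isoxazoline
Product: 20 β-hydroxy ketone (C8 ketone; tertiary C10 hydroxyl)
Conditions: Mo(CO)6, MeCN/H2O (15:1), 80 °C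
Reagents that add atoms: water O
Why: Reductive N–O cleavage of the isoxazoline by Mo(CO)6 and hydrolysis of the β-hydroxy imine unmask the aldol, and the reagent spares the vinyl iodide that hydrogenolysis over Raney nickel would remove.

Step 13
Reactants: 20 β-hydroxy ketone
Product: 21 diol (secondary C8 hydroxyl; tertiary C10 hydroxyl)
Conditions: (S)-2-methyl-CBS-oxazaborolidine, catecholborane, toluene, −78 °C; MeOH, then aq. NaOH
Reagents that add atoms: none
Why: Corey–Bakshi–Shibata reduction with the C7 branch as the large and the C9 methylene as the small substituent sets the C8 carbinol, and the Felkin–Anh preference from C7 points the same way.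

Step 14
Reactants: 21 diol
Product: 22 C8 tert-butyldimethylsilyl ether
Conditions: t-BuMe2SiOTf, 2,6-lutidine, CH2Cl2, −78 °C
Reagents that add atoms: tert-butyldimethylsilyl trifluoromethanesulfonate CC(C)(C)[Si](C)(C)OS(=O)(=O)C(F)(F)F
Why: Silylation with the silyl triflate at low temperature discriminates the secondary C8 hydroxyl from the tertiary C10 hydroxyl.

Step 15
Reactants: 22 C8 tert-butyldimethylsilyl ether
Product: 23 primary C5 alcohol
Conditions: DDQ (2,3-dichloro-5,6-dicyano-1,4-benzoquinone), CH2Cl2/pH 7 buffer, 0 °C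
Reagents that add atoms: none
Why: Oxidative cleavage of the p-methoxybenzyl ether by DDQ frees the primary alcohol and leaves both silyl ethers and the vinyl iodide.

Step 16
Reactants: 23 primary C5 alcohol
Product: 24 C5 aldehyde (open-chain iodo aldehyde)
Conditions: Dess–Martin periodinane, CH2Cl2, 0 °C to rt
Reagents that add atoms: none
Why: Dess–Martin oxidation gives the α-acyloxy aldehyde under neutral conditions without epimerising C6 and without touching the tertiary alcohol.

Step 17
Reactants: 24 C5 aldehyde
Product: 25 ten-membered carbocyclic allylic alcohol (C5 hydroxyl; C4 exocyclic methylene)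
Conditions: CrCl2, NiCl2 (cat.), DMSO/THF, rt, slow addition (0.002 M)
Reagents that add atoms: none
Why: Nozaki–Hiyama–Kishi reaction, in which the vinyl iodide is turned through nickel catalysis into a vinylchromium species that adds chemoselectively to the aldehyde and closes the ten-membered ring while installing the C4 methylene; the C5 configuration is left open because step 19 resets it.

Step 18
Reactants: 25 ten-membered carbocyclic allylic alcohol
Product: 26 C5 allylic methyl carbonate
Conditions: ClCO2Me, pyridine, 4-(dimethylamino)pyridine (cat.), CH2Cl2, 0 °C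
Reagents that add atoms: methyl chloroformate COC(=O)Cl
Why: Carbonate formation (acylation) is selective for the secondary allylic C5 hydroxyl over the tertiary C10 hydroxyl.

Step 19
Reactants: 26 C5 allylic methyl carbonate
Product: 27 bridged ether (11-oxabicyclo[4.4.1] core; rings A and B)
Conditions: Pd(PPh3)4 (10 mol %), THF, 50 °C
Reagents that add atoms: none
Why: Intramolecular Tsuji–Trost allylic etherification, in which the π-allylpalladium complex C5–C4–C15 is attacked across the ring at C5 by the C10 alkoxide (formed by the released methoxide); both C5 epimers converge by π–σ–π isomerisation at the CH2 terminus, and C5 is set by the bridge because only the cis-bridged ether can exist.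

Step 20
Reactants: 27 bridged ether
Product: 30 α-methylene lactone, via Mannich base 28 (not isolated), via ammonium iodide 29 (not isolated)
Conditions: LDA, THF, −78 °C; CH2=NMe2+ I− (Eschenmoser's salt), −78 to 0 °C; MeI, MeOH, rt; aq. NaHCO3, EtOAc
Reagents that add atoms: dimethylmethyleneiminium iodide C=[N+](C)C.[I-]
Why: Eschenmoser methylenation (enolate Mannich reaction, N-methylation, Hofmann-type elimination) builds the C11=C13 double bond, and since C11 becomes sp2 its transient configuration does not matter.

Step 21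
Reactants: 30 α-methylene lactone
Product: 31 C1 alcohol
Conditions: pyridinium p-toluenesulfonate (cat.), MeOH/CH2Cl2, 0 °C to rt
Reagents that add atoms: none
Why: Acid-catalysed methanolysis cleaves the triethylsilyl ether selectively beside the bulkier tert-butyldimethylsilyl ether.

Step 22
Reactants: 31 C1 alcohol
Product: 33 cross-conjugated dienone (C8 silyl ether), via ketone 32 (not isolated)
Conditions: IBX (2-iodoxybenzoic acid), DMSO, 25 °C, then 70 °C
Reagents that add atoms: none
Why: IBX oxidises the alcohol to the ketone and then dehydrogenates it through the enol (IBX dehydrogenation); the quaternary C10 leaves C2 as the only enolisable site, and the seven-membered ring forces the cis C2=C3 geometry.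

Step 23
Reactants: 33 cross-conjugated dienone
Product: 34 C8 alcohol
Conditions: HF·pyridine, pyridine, THF, 0 °C to rt
Reagents that add atoms: none
Why: Fluoride-mediated desilylation under buffered conditions spares the dienone, the methylene lactone and the bridging ether.

Step 24
Reactants: 34 C8 alcohol; 35 angelic acid ((Z)-2-methylbut-2-enoic acid)
Product: 37 target CNP0282559.1, via mixed anhydride 36 (not isolated)
Conditions: 35, 2,4,6-trichlorobenzoyl chloride, Et3N, toluene, rt; then 34, 75 °C
Reagents that add atoms: none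
Why: Yamaguchi-type esterification through the 2,4,6-trichlorobenzoyl mixed anhydride acylates the hindered C8 alcohol with retention at C8 and, run without a nucleophilic catalyst, should keep the Z geometry of the angelate.

**Compound list**

1 | (S)-4-benzyl-1,3-oxazolidin-2-one | O=C1OC[C@H](Cc2ccccc2)N1 | starting material
2 | methyl 4-chloro-4-oxobutanoate | COC(=O)CCC(Cl)=O | starting material
3 | methyl 4-[(S)-4-benzyl-2-oxo-1,3-oxazolidin-3-yl]-4-oxobutanoate | COC(=O)CCC(=O)N1[C@@H](Cc2ccccc2)COC1=O | intermediate
4 | 2-[(4-methoxybenzyl)oxy]acetaldehyde | COc1ccc(COCC=O)cc1 | starting material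
5 | syn-aldol adduct (β-hydroxy imide, present as its boron aldolate before work-up) | COC(=O)C[C@H](C(=O)N1[C@@H](Cc2ccccc2)COC1=O)[C@H](O)COCc1ccc(OC)cc1 | intermediate (not isolated)
6 | trans-γ-butyrolactone imide (acyl-oxazolidinone on C7, CH2OPMB on C6) | O=C1C[C@H](C(=O)N2[C@@H](Cc3ccccc3)COC2=O)[C@@H](COCc2ccc(OC)cc2)O1 | intermediate
7 | S-ethyl thioester of the lactone C7 carboxylic acid | O=C1C[C@H](C(=O)SCC)[C@@H](COCc2ccc(OC)cc2)O1 | intermediate
8 | lactone aldehyde (C8 formyl on C7) | O=C1C[C@H](C=O)[C@@H](COCc2ccc(OC)cc2)O1 | intermediate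
9 | lactone aldoxime, E/Z mixture (fragment 1) | O=C1C[C@H](C=NO)[C@@H](COCc2ccc(OC)cc2)O1 | intermediate
10 | pent-4-ynoic acid | C#CCCC(=O)O | starting material
11 | 4-iodopent-4-enoic acid | C=C(I)CCC(=O)O | intermediate
12 | 4-iodo-N-methoxy-N-methylpent-4-enamide | C=C(I)CCC(=O)N(C)OC | intermediate
13 | isopropenylmagnesium bromide | CC(=C)[Mg]Br | starting material
14 | 6-iodo-2-methylhepta-1,6-dien-3-one | C=C(C)C(=O)CCC(I)=C | intermediate
15 | (S)-6-iodo-2-methylhepta-1,6-dien-3-ol (fragment 2) | C=C(C)[C@@H](O)CCC(I)=C | intermediate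
16 | hydroximoyl chloride of 9 | O=C1C[C@H](C(Cl)=NO)[C@@H](COCc2ccc(OC)cc2)O1 | intermediate (not isolated)
17 | nitrile oxide of 9 | O=C1C[C@H](C#[N+][O-])[C@@H](COCc2ccc(OC)cc2)O1 | intermediate (not isolated)
18 | isoxazoline: lactone C7 on C8 (isoxazoline C3); C10 (isoxazoline C5) bears methyl and the (S)-CH(OH)CH2CH2C(I)=CH2 chain | O=C1C[C@H](C2=NO[C@](C)([C@@H](O)CCC(I)=C)C2)[C@@H](COCc3ccc(OC)cc3)O1 | intermediate
19 | C1 triethylsilyl ether of 18 | O=C1C[C@H](C2=NO[C@](C)([C@@H](O[Si](CC)(CC)CC)CCC(I)=C)C2)[C@@H](COCc3ccc(OC)cc3)O1 | intermediate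
20 | β-hydroxy ketone (C8 ketone, tertiary C10 hydroxyl) | O=C1C[C@H](C(=O)C[C@](C)(O)[C@@H](O[Si](CC)(CC)CC)CCC(I)=C)[C@@H](COCc2ccc(OC)cc2)O1 | intermediate
21 | diol (C8 (R)-carbinol, tertiary C10 hydroxyl) | O=C1C[C@H]([C@H](O)C[C@](C)(O)[C@@H](O[Si](CC)(CC)CC)CCC(I)=C)[C@@H](COCc2ccc(OC)cc2)O1 | intermediate
22 | C8 tert-butyldimethylsilyl ether of 21 | O=C1C[C@H]([C@H](O[Si](C)(C)C(C)(C)C)C[C@](C)(O)[C@@H](O[Si](CC)(CC)CC)CCC(I)=C)[C@@H](COCc2ccc(OC)cc2)O1 | intermediate
23 | primary C5 alcohol (PMB removed) | O=C1C[C@H]([C@H](O[Si](C)(C)C(C)(C)C)C[C@](C)(O)[C@@H](O[Si](CC)(CC)CC)CCC(I)=C)[C@@H](CO)O1 | intermediate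
24 | C5 aldehyde (open-chain iodo aldehyde) | O=C1C[C@H]([C@H](O[Si](C)(C)C(C)(C)C)C[C@](C)(O)[C@@H](O[Si](CC)(CC)CC)CCC(I)=C)[C@@H](C=O)O1 | intermediate
25 | ten-membered carbocycle with trans-fused lactone, C5 hydroxyl (epimer mixture), C4 exocyclic methylene, C1 OTES, C8 OTBS, C10 hydroxyl | C1C(=O)O[C@H]2[C@H]1[C@H](O[Si](C)(C)C(C)(C)C)C[C@](C)(O)[C@@H](O[Si](CC)(CC)CC)CCC(=C)C2O | intermediate
26 | C5 methyl carbonate of 25 (epimer mixture) | C1C(=O)O[C@H]2[C@H]1[C@H](O[Si](C)(C)C(C)(C)C)C[C@](C)(O)[C@@H](O[Si](CC)(CC)CC)CCC(=C)C2OC(=O)OC | intermediate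
27 | bridged ether: C5–O–C10 bridge, C4 exocyclic methylene, C1 OTES, C8 OTBS, saturated lactone | C1C(=O)O[C@H]2[C@H]1[C@H](O[Si](C)(C)C(C)(C)C)C[C@]1(C)O[C@H]2C(=C)CC[C@@H]1O[Si](CC)(CC)CC | intermediate
28 | Mannich base (C11 dimethylaminomethyl lactone, C11 undefined) | CN(C)CC1C(=O)O[C@H]2[C@H]1[C@H](O[Si](C)(C)C(C)(C)C)C[C@]1(C)O[C@H]2C(=C)CC[C@@H]1O[Si](CC)(CC)CC | intermediate (not isolated)
29 | trimethylammonium iodide of 28 | C[N+](C)(C)CC1C(=O)O[C@H]2[C@H]1[C@H](O[Si](C)(C)C(C)(C)C)C[C@]1(C)O[C@H]2C(=C)CC[C@@H]1O[Si](CC)(CC)CC.[I-] | intermediate (not isolated)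
30 | α-methylene lactone (C1 OTES, C8 OTBS) | C=C1C(=O)O[C@H]2[C@H]1[C@H](O[Si](C)(C)C(C)(C)C)C[C@]1(C)O[C@H]2C(=C)CC[C@@H]1O[Si](CC)(CC)CC | intermediate
31 | C1 alcohol (C8 OTBS) | C=C1C(=O)O[C@H]2[C@H]1[C@H](O[Si](C)(C)C(C)(C)C)C[C@]1(C)O[C@H]2C(=C)CC[C@@H]1O | intermediate
32 | C1 ketone with saturated C2–C3 | C=C1C(=O)O[C@H]2[C@H]1[C@H](O[Si](C)(C)C(C)(C)C)C[C@]1(C)O[C@H]2C(=C)CCC1=O | intermediate (not isolated)
33 | cross-conjugated dienone (C8 OTBS) | C=C1C(=O)O[C@H]2[C@H]1[C@H](O[Si](C)(C)C(C)(C)C)C[C@]1(C)O[C@H]2C(=C)C=CC1=O | intermediate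
34 | C8 alcohol (deacyl target) | C=C1C(=O)O[C@H]2[C@H]1[C@H](O)C[C@]1(C)O[C@H]2C(=C)C=CC1=O | intermediate
35 | angelic acid | C/C=C(/C)C(=O)O | starting material
36 | angelic 2,4,6-trichlorobenzoic mixed anhydride | C/C=C(/C)C(=O)OC(=O)c1c(Cl)cc(Cl)cc1Cl | intermediate (not isolated)
37 | CNP0282559.1 | C=C1C(=O)O[C@H]2[C@H]1[C@H](OC(=O)/C(C)=C\C)C[C@]1(C)O[C@H]2C(=C)C=CC1=O | target

**Count and risks**

Total step count: 24. Longest linear sequence: 20 steps (steps 1–5, then 10–24).

Steps most likely to fail:

Step 17. Intermolecular coupling may outrun closure of the ten-membered ring from the flexible open chain, and the vinylchromium species may be protonated before it finds the aldehyde. The fallback sets out from 19 and comes back at 26; it closes the ring before the isoxazoline is opened, so that the five-membered ring locks C8, C9 and C10 and takes rotors out of the chain. DDQ cleaves the PMB ether of 19 to the isoxazoline primary alcohol F1, and Dess–Martin oxidation gives the isoxazoline aldehyde F2. CrCl2 with catalytic NiCl2 under high dilution then closes the carbocycle to the macrocyclic isoxazoline carbinol F3, and methyl chloroformate in pyridine gives the macrocyclic isoxazoline carbonate F4. Mo(CO)6 in wet MeCN opens the isoxazoline to the macrocyclic β-hydroxy ketone F5, the (S)-CBS reduction with catecholborane gives the macrocyclic diol F6, and silylation of the C8 hydroxyl with t-BuMe2SiOTf and 2,6-lutidine gives 26.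

Step 19. The alkoxide may attack the CH2 terminus (C15) of the π-allyl complex instead of C5, which would give an isomeric ether with an endocyclic C4=C5 double bond, or methoxide may capture the complex. The fallback sets out from 25 and comes back at 27; it removes the allyl system so that only C5 can be attacked. Ozonolysis of the exocyclic methylene of 25 (O3, CH2Cl2/MeOH, −78 °C; Me2S) gives the α-hydroxy ketone F7, and MsCl with Et3N gives the α-keto mesylate F8. Cs2CO3 in MeCN then induces transannular SN2 displacement by the C10 hydroxyl to give the bridged ketone F9; the α-keto mesylate can epimerise at C5 under these conditions, so both epimers should drain through the one that can bridge. Wittig methylenation with Ph3P=CH2 in THF restores the C4 methylene and gives 27.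

Step 22. After the alcohol oxidation the dehydrogenation may be sluggish or unselective, and prolonged heating may degrade the diene-containing product oxidatively. The fallback sets out from 31 and comes back at 33. Dess–Martin oxidation of 31 gives ketone 32, isolated in this variant; Me3SiOTf and Et3N convert it regiospecifically (C10 is quaternary) into the trimethylsilyl enol ether F10, and Saegusa–Ito oxidation with Pd(OAc)2 in MeCN gives 33.

**Further compounds**

F1 | step 17 | isoxazoline primary alcohol | O=C1C[C@H](C2=NO[C@](C)([C@@H](O[Si](CC)(CC)CC)CCC(I)=C)C2)[C@@H](CO)O1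
F2 | step 17 | isoxazoline aldehyde | O=C1C[C@H](C2=NO[C@](C)([C@@H](O[Si](CC)(CC)CC)CCC(I)=C)C2)[C@@H](C=O)O1
F3 | step 17 | macrocyclic isoxazoline carbinol (C5 epimers) | C1C(=O)O[C@H]2[C@H]1C1=NO[C@@](C)(C1)[C@@H](O[Si](CC)(CC)CC)CCC(=C)C2O
F4 | step 17 | macrocyclic isoxazoline carbonate | C1C(=O)O[C@H]2[C@H]1C1=NO[C@@](C)(C1)[C@@H](O[Si](CC)(CC)CC)CCC(=C)C2OC(=O)OC
F5 | step 17 | macrocyclic β-hydroxy ketone | C1C(=O)O[C@H]2[C@H]1C(=O)C[C@](C)(O)[C@@H](O[Si](CC)(CC)CC)CCC(=C)C2OC(=O)OC
F6 | step 17 | macrocyclic diol | C1C(=O)O[C@H]2[C@H]1[C@H](O)C[C@](C)(O)[C@@H](O[Si](CC)(CC)CC)CCC(=C)C2OC(=O)OC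
F7 | step 19 | α-hydroxy ketone (C4 ketone, C5 hydroxyl) | C1C(=O)O[C@H]2[C@H]1[C@H](O[Si](C)(C)C(C)(C)C)C[C@](C)(O)[C@@H](O[Si](CC)(CC)CC)CCC(=O)C2O
F8 | step 19 | α-keto mesylate | C1C(=O)O[C@H]2[C@H]1[C@H](O[Si](C)(C)C(C)(C)C)C[C@](C)(O)[C@@H](O[Si](CC)(CC)CC)CCC(=O)C2OS(C)(=O)=O
F9 | step 19 | bridged ketone (C4 ketone) | C1C(=O)O[C@H]2[C@H]1[C@H](O[Si](C)(C)C(C)(C)C)C[C@]1(C)O[C@H]2C(=O)CC[C@@H]1O[Si](CC)(CC)CC
F10 | step 22 | trimethylsilyl enol ether (C1=C2) | C=C1C(=O)O[C@H]2[C@H]1[C@H](O[Si](C)(C)C(C)(C)C)C[C@]1(C)O[C@H]2C(=C)CC=C1O[Si](C)(C)C
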